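## Analysis of the target

The target 21 is a diaryl ether of two benzene rings with no stereocentres, so the whole problem is where the oxygens sit and how they are told apart. Ring A is a phloroglucinol unit whose three oxygens all differ: C1 carries a hydrogen sulfate ester, C3 a free hydroxyl and C5 the ether oxygen to ring B. Ring B is tetraoxygenated: its C1 holds the ether oxygen between hydroxyls on C2 and C6, and C4, para to the ether, carries the second hydrogen sulfate. The aryl sulfate monoesters are strongly acidic, very polar and acid-labile, and the unprotected ring B is a hydroxylated hydroquinone that oxidises easily to a quinone. The sulfates therefore have to come late and the free phenols last. Two things make the synthesis hard. The ether oxygen on ring B is flanked by two ortho oxygens, which hinders a direct aryl–oxygen coupling. Of the five phenolic oxygens exactly two, one per ring, must be sulfated, and C1 and C3 of ring A would be equivalent in any symmetric resorcinol precursor. The strategy rests on the 1,3,5 relationship of the ring A oxygens: C1 can be a ketene carbonyl carbon, C3 the oxygen-bearing carbon of a silyloxyalkyne and C5 the C3 of a 3-aryloxycyclobutenone, so the three oxygens arrive as free phenol, silyl ether and aryl ether.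

## Retrosynthetic reasoning

**21 back to 20 and 19.** The two benzyl–oxygen bonds on C2 and C6 of ring B and the silicon–oxygen bond on C3 of ring A are cut last. These three oxygens must end as free hydroxyls, and unmasking them after the sulfates are in place keeps the oxidation-prone ring B protected for as long as possible. The forward steps must cleave a silyl ether and two benzyl ethers without touching aryl sulfate monoesters; neutral desilylation and neutral hydrogenolysis should do this.

**19 back to 18.** Both sulfur–oxygen bonds are cut together, giving the diphenol 18, whose only free hydroxyls are on C1 of ring A and C4 of ring B. No site selection is then needed at the sulfation stage; the forward step only has to go to completion on two unhindered phenols.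

**18 back to 17.** The hydroxyl on C4 of ring B is traced to the methoxymethyl acetal of 17. An acetal tolerates base and heat earlier in the route and comes off with dilute acid, which benzyl ethers and a hindered aryl silyl ether withstand.

**17 back to 8 and 13.** This is the key disconnection. Ring A is opened at C1–C2 and C3–C4, so that C2 and C3 come from the silyloxyalkyne 13 and C1, C4, C5 and C6 from the cyclobutenone 8. Cutting here, and not at the diaryl ether, gives ring A with its three oxygens already different (free hydroxyl, silyl ether, aryl ether). It also moves the making of the hindered ether to an earlier stage, where the carbon partner is an unhindered vinylic carbon. The forward reaction must open 8 to the vinylketene 14, join it to 13 with the correct orientation to give 15, and let 15 reorganise through the dienylketene 16 to the phenol.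

**8 back to 4 and 7.** The vinylic carbon–oxygen bond of 8 is cut, giving the phenol 4 and the chloro enone 7. The flanked phenoxide of 4 only has to attack the unhindered C3 of 7 in an addition–elimination.

**7 back to 6 and 5.** The chloro enone 7 is the vinylogous acid chloride of the dione 6, which comes from hydrolysis of the vinylogous ester 5. Both are functional-group changes on an intact four-membered ring.

**4 back to 3, 2 and 1.** The acetal carbon–oxygen bond of 4 is cut to give the hydroquinone 3, whose two hydroxyls differ in hindrance and acidity. Compound 3 is the reduced form of the quinone 2, and 2 arises by oxidation of the phenol 1 at its free para position. The fourth oxygen of ring B is thus placed exactly between the two benzyloxy groups.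

**13 back to 12, 9 and 10.** The silicon–oxygen bond of 13 is cut to give the silyl chloride 10 and the ynolate 12. The ynolate is traced to the isoxazole 9, whose C5-lithiated form 11 should fall apart into 12 and a nitrile. This provides the two-carbon unit C2–C3 of ring A with its oxygen already attached.

## Alternatives that were turned down

**Alternative 1:** No ring is built. Both sulfate-bearing carbon–oxygen bonds are traced back to C–H bonds of 1,3-bis(triisopropylsilyloxy)-2-[3-(triisopropylsilyloxy)phenoxy]benzene A2. In the forward step one sterically governed iridium-catalysed C–H borylation with a bipyridine ligand, followed by peroxide oxidation in the same pot, would give 3-[4-hydroxy-2,6-bis(triisopropylsilyloxy)phenoxy]-5-(triisopropylsilyloxy)phenol A1.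
- For it: C1–H of ring A is the only C–H meta to both substituents, and C4–H of ring B is the only one not ortho to a silyloxy group. A1 has exactly the two sulfate sites free, and sulfation followed by desilylation would finish the synthesis.
- Against it: A2 must first be assembled by coupling a phenol with two ortho oxygens to an aryl halide, which is the hindered bond formation the chosen route avoids. Two independent C–H functionalisations must both go to completion in one molecule, and partly borylated material would be hard to separate.
- Comparison: this route is shorter and is stronger on step economy. The chosen strategy offers in return a ring A whose oxygens are differentiated by construction and an ether made by addition–elimination at an unhindered carbon.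

**Alternative 2:** Ring B is cut at C1–C2 and traced to 6-{[3-(benzyloxy)-5-(methoxymethoxy)phenoxy]methyl}-4-(methoxymethoxy)-2H-pyran-2-one A4. A magnesium alkoxide would open the lactone, and the carbanion on the aryloxy-bearing carbon would attack the liberated ester to give 2-[3-(benzyloxy)-5-(methoxymethoxy)phenoxy]-5-(methoxymethoxy)benzene-1,3-diol A3.
- For it: the ether oxygen is attached by alkylation of an unhindered ring A phenoxide at a primary carbon, which is easier than any aryl–oxygen coupling and at least as good as the addition–elimination used here. The ring closure follows a polyketide pattern.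
- Against it: the closing Claisen step asks a hindered, oxygen-substituted carbanion to acylate an ester deactivated by a β-alkoxy group, while the doubly activated methylene between the enol ether and the ketone is deprotonated more easily. A3 also has the two flanking ring B hydroxyls free, and they must be protected again before the sulfate sites can be unmasked.
- Comparison: the step count is no shorter. The chosen benzannulation runs under neutral thermal conditions with no competing enolate chemistry and delivers the sulfate site of ring A already free.

**Alternative 3:** Ring B is cut at C2–C3 and C5–C6. An alkoxide-mediated double Claisen condensation of dimethyl 2-[3-(benzyloxy)-5-(methoxymethoxy)phenoxy]propanedioate A6 with dimethyl 3-oxopentanedioate A7 would give dimethyl 5-[3-(benzyloxy)-5-(methoxymethoxy)phenoxy]-2,4,6-trihydroxybenzene-1,3-dicarboxylate A5.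
- For it: both components are cheap, the aryl ether bond of A6 is made at an sp3 carbon, and the annulation is convergent. On cost of materials it is stronger than the chosen route.
- Against it: the base converts both A6 and A7 into stabilised enolates, so the ester groups of A6 become poor electrophiles. A5 then needs two ester hydrolyses and two decarboxylations. It also leaves three free hydroxyls on ring B, and the one that must be sulfated lies between the two esters and is the least reactive.
- Comparison: the chosen strategy spends more effort on its building blocks but needs no later correction of oxidation level or of oxygen differentiation on either ring.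

Key step: step 8

Remark on the chemistry: the sulfate esters 19, 20 and 21 are written as free hydrogen sulfates, as in the target SMILES. In the flask 19 and 20 are best carried as bis(tetrabutylammonium) salts, and the protons are restored on an acidic resin after step 12.

## Route

**Step 1**
Reactants: 1 3,5-bis(benzyloxy)phenol
Product: 2 2,6-bis(benzyloxy)cyclohexa-2,5-diene-1,4-dione
Conditions: (KSO3)2NO (2.2 equiv), KH2PO4, H2O/acetone, rt
Reagents that add atoms: potassium nitrosodisulfonate, [K+].[K+].[O]N(S(=O)(=O)[O-])S(=O)(=O)[O-]
Why: Teuber oxidation: the nitroxyl radical abstracts the phenolic hydrogen and a second equivalent delivers oxygen to the free para carbon, so a phenol with an open para position should give the para-quinone. The benzyl ethers are inert to this one-electron oxidant.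

**Step 2**
Reactants: 2 2,6-bis(benzyloxy)cyclohexa-2,5-diene-1,4-dione
Product: 3 2,6-bis(benzyloxy)benzene-1,4-diol
Conditions: Na2S2O4, H2O/EtOAc, rt, N2
Reagents that add atoms: none
Why: Dithionite reduction of a quinone to its hydroquinone; unlike catalytic hydrogenation it leaves the benzyl ethers alone. The air-sensitive product is to be used at once.

**Step 3**
Reactants: 3 2,6-bis(benzyloxy)benzene-1,4-diol
Product: 4 2,6-bis(benzyloxy)-4-(methoxymethoxy)phenol
Conditions: MOMCl (1.0 equiv), iPr2NEt, CH2Cl2, −20 → 0 °C, Ar
Reagents that add atoms: chloromethyl methyl ether, COCCl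
Why: Williamson-type O-alkylation with one equivalent of electrophile. The C4 hydroxyl has two ortho hydrogens and two meta benzyloxy groups, so it is both less hindered and more acidic than the C1 hydroxyl, which is buttressed by two ortho benzyloxy groups and remains free as the future ether oxygen.

**Step 4**
Reactants: 5 3-ethoxycyclobut-2-en-1-one
Product: 6 cyclobutane-1,3-dione
Conditions: 1 M HCl, H2O/THF, rt
Reagents that add atoms: water, O
Why: Acid hydrolysis of a vinylogous ester by addition of water at C3 and loss of ethanol; this is the established access to the dione.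

**Step 5**
Reactants: 6 cyclobutane-1,3-dione
Product: 7 3-chlorocyclobut-2-en-1-one
Conditions: (COCl)2 (1.05 equiv), DMF (cat.), CH2Cl2, 0 °C → rt
Reagents that add atoms: oxalyl chloride, O=C(Cl)C(=O)Cl
Why: Conversion of a vinylogous acid into its vinylogous acid chloride through the enol chlorooxalate, as practised on cyclohexane-1,3-dione and on squaric acid. The moisture-sensitive product is concentrated cold and used directly.

**Step 6**
Reactants: 7 3-chlorocyclobut-2-en-1-one; 4 2,6-bis(benzyloxy)-4-(methoxymethoxy)phenol
Product: 8 3-[2,6-bis(benzyloxy)-4-(methoxymethoxy)phenoxy]cyclobut-2-en-1-one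
Conditions: K2CO3, MeCN, 0 °C → rt, Ar
Reagents that add atoms: none
Why: Vinylogous acyl substitution (addition–elimination): the phenoxide oxygen adds to C3 of the β-chloro enone and chloride leaves. The flanked phenoxide meets an unhindered sp2 carbon, so the hindered ether should form without a metal catalyst.

**Step 7**
Reactants: 9 3-phenylisoxazole; 10 triisopropylsilyl chloride
Product: 13 (triisopropylsilyloxy)acetylene, via 5-lithio-3-phenylisoxazole 11 (not isolated), via lithium ethynolate 12 (not isolated)
Conditions: n-BuLi (1.0 equiv), THF, −78 → −40 °C; then 10, −78 → 0 °C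
Reagents that add atoms: none
Why: Deprotonation at C5 of a 3-arylisoxazole is followed by cycloreversion with N–O cleavage to benzonitrile and the ynolate, a known way to generate ynolates. The bulky silyl chloride should silylate oxygen, and the triisopropylsilyl group slows the 1,3-shift to a silylketene. The product is separated from benzonitrile by bulb-to-bulb distillation.

**Step 8**
Reactants: 8 3-[2,6-bis(benzyloxy)-4-(methoxymethoxy)phenoxy]cyclobut-2-en-1-one; 13 (triisopropylsilyloxy)acetylene
Product: 17 3-[2,6-bis(benzyloxy)-4-(methoxymethoxy)phenoxy]-5-(triisopropylsilyloxy)phenol, via vinylketene 14 (not isolated), via vinylcyclobutenone 15 (not isolated), via dienylketene 16 (not isolated)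
Conditions: 13 (2.5 equiv), toluene, 110 → 145 °C, sealed tube, Ar
Reagents that add atoms: none
Why: Proposed new method: the closest known reaction is the Danheiser benzannulation of cyclobutenones with silyloxyalkynes, which is established for carbon-substituted cyclobutenones but not for one whose C3 carries an aryloxy group, so the vinylogous ester 8 is the untested element. Thermal four-electron conrotatory opening of 8 should give the (1-aryloxyvinyl)ketene 14; the donor on C3 stabilises 8, which is why a higher temperature is planned. The electron-rich alkyne 13 then adds across the ketene C=C bond in a [2+2] cycloaddition that forms C1–C2 and C3–C4 of ring A and gives the 4-vinylcyclobutenone 15, whose single stereogenic carbon is racemic and is erased in the next event. Reversible four-electron opening of 15 gives the dienylketene 16, and the isomer with the vinyl group cis to the ketene closes ring A by thermal disrotatory six-electron electrocyclisation between C1 and C6, after which enolisation of the cyclohexadienone gives 17. The only selectivity needed is the orientation of the [2+2] step, and polarity fixes it: the unsubstituted, nucleophilic alkyne carbon bonds to the electrophilic ketene carbonyl carbon, which places the silyloxy group meta to both the new hydroxyl and the aryloxy group. No stereocentre survives into 17, and every event is neutral and thermal, so the benzyl, methoxymethyl and silyl ethers should be untouched. The excess of 13 is meant to intercept 14 before the phenol 17 can add to it.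

**Step 9**
Reactants: 17 3-[2,6-bis(benzyloxy)-4-(methoxymethoxy)phenoxy]-5-(triisopropylsilyloxy)phenol
Product: 18 3-[2,6-bis(benzyloxy)-4-hydroxyphenoxy]-5-(triisopropylsilyloxy)phenol
Conditions: HCl (cat.), MeOH/THF, 40 °C
Reagents that add atoms: none
Why: Acid-catalysed acetal exchange removes the methoxymethyl group as dimethoxymethane. The hindered aryl triisopropylsilyl ether, whose oxygen is weakly basic, and the benzyl ethers should withstand dilute methanolic acid.

**Step 10**
Reactants: 18 3-[2,6-bis(benzyloxy)-4-hydroxyphenoxy]-5-(triisopropylsilyloxy)phenol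
Product: 19 3-[2,6-bis(benzyloxy)-4-(sulfooxy)phenoxy]-5-(triisopropylsilyloxy)phenyl hydrogen sulfate
Conditions: SO3·pyridine (6 equiv), pyridine, 45 °C; work-up with aq. Bu4NOH
Reagents that add atoms: sulfur trioxide–pyridine complex, O=S(=O)([O-])[n+]1ccccc1
Why: O-sulfation of phenols with an amine–SO3 complex. The two free hydroxyls are the only nucleophilic sites and both are unhindered, so an excess of reagent should convert both.

**Step 11**
Reactants: 19 3-[2,6-bis(benzyloxy)-4-(sulfooxy)phenoxy]-5-(triisopropylsilyloxy)phenyl hydrogen sulfate
Product: 20 3-[2,6-bis(benzyloxy)-4-(sulfooxy)phenoxy]-5-hydroxyphenyl hydrogen sulfate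
Conditions: Bu4NF, AcOH, THF, 0 °C
Reagents that add atoms: none
Why: Fluoride-induced cleavage of an aryl silyl ether, driven by the strong Si–F bond. Buffered fluoride does not attack sulfate monoester anions or benzyl ethers.

**Step 12**
Reactants: 20 3-[2,6-bis(benzyloxy)-4-(sulfooxy)phenoxy]-5-hydroxyphenyl hydrogen sulfate
Product: 21 3-[2,6-dihydroxy-4-(sulfooxy)phenoxy]-5-hydroxyphenyl hydrogen sulfate
Conditions: H2 (1 atm), Pd/C, MeOH, rt; then Dowex 50W (H+ form), H2O, 0 °C
Reagents that add atoms: none
Why: Hydrogenolysis of the two benzyl ethers; aryl sulfate monoesters and the diaryl ether are inert to H2 over Pd/C in neutral methanol. The short cold pass through the acidic resin exchanges the counter-ions for protons, and the product is kept cold and oxygen-free.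

## Compound list

1 | 3,5-bis(benzyloxy)phenol | Oc1cc(OCc2ccccc2)cc(OCc2ccccc2)c1 | starting material
2 | 2,6-bis(benzyloxy)cyclohexa-2,5-diene-1,4-dione | O=C1C=C(OCc2ccccc2)C(=O)C(OCc2ccccc2)=C1 | intermediate
3 | 2,6-bis(benzyloxy)benzene-1,4-diol | Oc1cc(OCc2ccccc2)c(O)c(OCc2ccccc2)c1 | intermediate
4 | 2,6-bis(benzyloxy)-4-(methoxymethoxy)phenol | COCOc1cc(OCc2ccccc2)c(O)c(OCc2ccccc2)c1 | intermediate
5 | 3-ethoxycyclobut-2-en-1-one | CCOC1=CC(=O)C1 | starting material
6 | cyclobutane-1,3-dione | O=C1CC(=O)C1 | intermediate
7 | 3-chlorocyclobut-2-en-1-one | O=C1C=C(Cl)C1 | intermediate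
8 | 3-[2,6-bis(benzyloxy)-4-(methoxymethoxy)phenoxy]cyclobut-2-en-1-one | O=C1C=C(Oc2c(OCc3ccccc3)cc(OCOC)cc2OCc2ccccc2)C1 | intermediate
9 | 3-phenylisoxazole | c1ccc(-c2ccon2)cc1 | starting material
10 | triisopropylsilyl chloride | CC(C)[Si](Cl)(C(C)C)C(C)C | starting material
11 | 5-lithio-3-phenylisoxazole | [Li]c1cc(-c2ccccc2)no1 | intermediate
12 | lithium ethynolate | [Li+].[O-]C#C | intermediate
13 | (triisopropylsilyloxy)acetylene | C#CO[Si](C(C)C)(C(C)C)C(C)C | intermediate
14 | 3-[2,6-bis(benzyloxy)-4-(methoxymethoxy)phenoxy]buta-1,3-dien-1-one | O=C=CC(=C)Oc1c(OCc2ccccc2)cc(OCOC)cc1OCc1ccccc1 | intermediate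
15 | 4-{1-[2,6-bis(benzyloxy)-4-(methoxymethoxy)phenoxy]ethenyl}-3-(triisopropylsilyloxy)cyclobut-2-en-1-one (racemic) | O=C1C=C(O[Si](C(C)C)(C(C)C)C(C)C)C1C(=C)Oc1c(OCc2ccccc2)cc(OCOC)cc1OCc1ccccc1 | intermediate
16 | (3E)-5-[2,6-bis(benzyloxy)-4-(methoxymethoxy)phenoxy]-3-(triisopropylsilyloxy)hexa-1,3,5-trien-1-one | O=C=C/C(O[Si](C(C)C)(C(C)C)C(C)C)=C\C(=C)Oc1c(OCc2ccccc2)cc(OCOC)cc1OCc1ccccc1 | intermediate
17 | 3-[2,6-bis(benzyloxy)-4-(methoxymethoxy)phenoxy]-5-(triisopropylsilyloxy)phenol | Oc1cc(O[Si](C(C)C)(C(C)C)C(C)C)cc(Oc2c(OCc3ccccc3)cc(OCOC)cc2OCc2ccccc2)c1 | intermediate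
18 | 3-[2,6-bis(benzyloxy)-4-hydroxyphenoxy]-5-(triisopropylsilyloxy)phenol | Oc1cc(O[Si](C(C)C)(C(C)C)C(C)C)cc(Oc2c(OCc3ccccc3)cc(O)cc2OCc2ccccc2)c1 | intermediate
19 | 3-[2,6-bis(benzyloxy)-4-(sulfooxy)phenoxy]-5-(triisopropylsilyloxy)phenyl hydrogen sulfate | O=S(=O)(O)Oc1cc(O[Si](C(C)C)(C(C)C)C(C)C)cc(Oc2c(OCc3ccccc3)cc(OS(=O)(=O)O)cc2OCc2ccccc2)c1 | intermediate
20 | 3-[2,6-bis(benzyloxy)-4-(sulfooxy)phenoxy]-5-hydroxyphenyl hydrogen sulfate | O=S(=O)(O)Oc1cc(O)cc(Oc2c(OCc3ccccc3)cc(OS(=O)(=O)O)cc2OCc2ccccc2)c1 | intermediate
21 | 3-[2,6-dihydroxy-4-(sulfooxy)phenoxy]-5-hydroxyphenyl hydrogen sulfate | O=S(=O)(O)Oc1cc(O)cc(Oc2c(O)cc(OS(=O)(=O)O)cc2O)c1 | target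

## Step count and least certain steps

Total: 12 steps. Longest linear sequence: 9 steps (steps 1, 2, 3, 6, 8, 9, 10, 11, 12, from 1 to 21). The cyclobutenone branch (steps 4 and 5) and the alkyne branch (step 7) join it at steps 6 and 8.

**Step 8 (key step, proposed new method).**
- Most likely failure: the ring opening of 8 is too slow. The aryloxy group on C3 makes 8 a stabilised vinylogous ester, and at the temperature needed the alkyne 13 may already be isomerising by 1,3-silyl shift to a silylketene. A second risk is acylation of the product phenol by the vinylketene 14.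
- First resort: irradiation of 8 at room temperature to open the ring, then gentle heating.
- Fallback (known chemistry), from 4 back to 17: 5-bromoresorcinol would be O-allylated (allyl bromide, K2CO3, acetone) to 1-bromo-3,5-bis(prop-2-en-1-yloxy)benzene F1. An Ullmann ether synthesis tuned for hindered phenols (CuI, picolinic acid, K3PO4, DMSO, 90 °C) would join F1 to 4 and give 1,3-bis(benzyloxy)-2-[3,5-bis(prop-2-en-1-yloxy)phenoxy]-5-(methoxymethoxy)benzene F2. Allyl transfer to morpholine with Pd(PPh3)4 would free 5-[2,6-bis(benzyloxy)-4-(methoxymethoxy)phenoxy]benzene-1,3-diol F3. Monosilylation with one equivalent of triisopropylsilyl chloride 10 and imidazole, with recycling of unreacted and doubly silylated material, would give 17. This fallback gives up the built-in differentiation of ring A and relies on a statistical monoprotection.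

**Step 6 (with the labile chloro enone 7 from step 5).**
- Most likely failure: the phenoxide attacks the strained carbonyl group and the ring opens, or 7 is lost by hydrolysis or self-condensation before substitution at C3.
- Fallback, from 4 back to 8: the phenol 4 would be added to trichloroethylene (K2CO3, DMF, 70 °C) to give 1,3-bis(benzyloxy)-2-{[(E)-1,2-dichloroethenyl]oxy}-5-(methoxymethoxy)benzene F4. Elimination and chlorine–lithium exchange (n-BuLi, 2.2 equiv, THF, −78 °C, then MeOH) would give 1,3-bis(benzyloxy)-2-(ethynyloxy)-5-(methoxymethoxy)benzene F5. A [2+2] cycloaddition with dichloroketene (Cl3CCOCl, Zn–Cu couple, Et2O) would give 3-[2,6-bis(benzyloxy)-4-(methoxymethoxy)phenoxy]-4,4-dichlorocyclobut-2-en-1-one F6. Reduction with Zn, AcOH and TMEDA in EtOH would give 8. The four-membered ring is then built on the ether oxygen and no substitution at a cyclobutenone is needed.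

**Step 7.**
- Most likely failure: silylation of the ynolate 12 at carbon or a 1,3-silyl shift during isolation, either of which leads to a silylketene. Addition of the organolithium to the C=N bond of 9 or to the liberated nitrile is a second risk.
- Fallback, from 10 back to 13: acetylene would be deprotonated (n-BuLi, THF, −78 °C) to lithium acetylide F7. F7 would be oxidised with LiOOtBu, made in the flask from t-BuOOH and LiN(SiMe3)2, to the same ynolate 12. Silylation with 10 would give 13. This gives the ynolate free of nitrile and of ring-derived by-products.

**Step 3.**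
- Most likely failure: poor site selectivity, with alkylation at the flanked hydroxyl or at both hydroxyls, and reoxidation of 3 to 2 by air.
- Fallback, from 1 back to 4: Vilsmeier–Haack formylation of 1 (POCl3, DMF, then aqueous NaOAc) would give 2,6-bis(benzyloxy)-4-hydroxybenzaldehyde F8; its symmetry distinguishes it from the ortho-formylated isomer. Methoxymethylation (MOMCl, iPr2NEt) would give 2,6-bis(benzyloxy)-4-(methoxymethoxy)benzaldehyde F9. Baeyer–Villiger oxidation (mCPBA, NaHCO3, CH2Cl2) would give 2,6-bis(benzyloxy)-4-(methoxymethoxy)phenyl formate F10. Methanolysis (K2CO3, MeOH) would give 4. The acetal is then placed on the only free hydroxyl, and the flanked oxygen is introduced afterwards.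

## Further compounds

F1 | step 8 | 1-bromo-3,5-bis(prop-2-en-1-yloxy)benzene | C=CCOc1cc(Br)cc(OCC=C)c1
F2 | step 8 | 1,3-bis(benzyloxy)-2-[3,5-bis(prop-2-en-1-yloxy)phenoxy]-5-(methoxymethoxy)benzene | C=CCOc1cc(OCC=C)cc(Oc2c(OCc3ccccc3)cc(OCOC)cc2OCc2ccccc2)c1
F3 | step 8 | 5-[2,6-bis(benzyloxy)-4-(methoxymethoxy)phenoxy]benzene-1,3-diol | Oc1cc(O)cc(Oc2c(OCc3ccccc3)cc(OCOC)cc2OCc2ccccc2)c1
F4 | step 6 | 1,3-bis(benzyloxy)-2-{[(E)-1,2-dichloroethenyl]oxy}-5-(methoxymethoxy)benzene | Cl/C=C(/Cl)Oc1c(OCc2ccccc2)cc(OCOC)cc1OCc1ccccc1
F5 | step 6 | 1,3-bis(benzyloxy)-2-(ethynyloxy)-5-(methoxymethoxy)benzene | C#COc1c(OCc2ccccc2)cc(OCOC)cc1OCc1ccccc1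
F6 | step 6 | 3-[2,6-bis(benzyloxy)-4-(methoxymethoxy)phenoxy]-4,4-dichlorocyclobut-2-en-1-one | O=C1C=C(Oc2c(OCc3ccccc3)cc(OCOC)cc2OCc2ccccc2)C1(Cl)Cl
F7 | step 7 | lithium acetylide | [Li+].[C-]#C
F8 | step 3 | 2,6-bis(benzyloxy)-4-hydroxybenzaldehyde | O=Cc1c(OCc2ccccc2)cc(O)cc1OCc1ccccc1
F9 | step 3 | 2,6-bis(benzyloxy)-4-(methoxymethoxy)benzaldehyde | O=Cc1c(OCc2ccccc2)cc(OCOC)cc1OCc1ccccc1
F10 | step 3 | 2,6-bis(benzyloxy)-4-(methoxymethoxy)phenyl formate | O=COc1c(OCc2ccccc2)cc(OCOC)cc1OCc1ccccc1
A1 | alternative 1 | 3-[4-hydroxy-2,6-bis(triisopropylsilyloxy)phenoxy]-5-(triisopropylsilyloxy)phenol | Oc1cc(O[Si](C(C)C)(C(C)C)C(C)C)cc(Oc2c(O[Si](C(C)C)(C(C)C)C(C)C)cc(O)cc2O[Si](C(C)C)(C(C)C)C(C)C)c1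
A2 | alternative 1 | 1,3-bis(triisopropylsilyloxy)-2-[3-(triisopropylsilyloxy)phenoxy]benzene | CC(C)[Si](Oc1cccc(Oc2c(O[Si](C(C)C)(C(C)C)C(C)C)cccc2O[Si](C(C)C)(C(C)C)C(C)C)c1)(C(C)C)C(C)C
A3 | alternative 2 | 2-[3-(benzyloxy)-5-(methoxymethoxy)phenoxy]-5-(methoxymethoxy)benzene-1,3-diol | Oc1cc(OCOC)cc(O)c1Oc1cc(OCc2ccccc2)cc(OCOC)c1
A4 | alternative 2 | 6-{[3-(benzyloxy)-5-(methoxymethoxy)phenoxy]methyl}-4-(methoxymethoxy)-2H-pyran-2-one | O=C1C=C(OCOC)C=C(COc2cc(OCc3ccccc3)cc(OCOC)c2)O1
A5 | alternative 3 | dimethyl 5-[3-(benzyloxy)-5-(methoxymethoxy)phenoxy]-2,4,6-trihydroxybenzene-1,3-dicarboxylate | COC(=O)c1c(O)c(C(=O)OC)c(O)c(Oc2cc(OCc3ccccc3)cc(OCOC)c2)c1O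
A6 | alternative 3 | dimethyl 2-[3-(benzyloxy)-5-(methoxymethoxy)phenoxy]propanedioate | COC(=O)C(Oc1cc(OCc2ccccc2)cc(OCOC)c1)C(=O)OC
A7 | alternative 3 | dimethyl 3-oxopentanedioate | COC(=O)CC(=O)CC(=O)OC
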